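**Assumption:** the target has no stereocentre and no stereogenic double bond, so it is achiral; "single enantiomer" is read as the single constitutional isomer shown (side chain at C8, not C6).

## Retrosynthetic overview

1. Target 9 ⇐ 7‑O‑prenyl flavonol 8 by aromatic Claisen rearrangement (O7 → C8), which turns the prenyl ether into the 1,1‑dimethylallyl group.
2. 8 ⇐ chalcone 5 by a one‑pot pyranone closure that forms the O1–C2 ring bond and the C3–O bond (key C–O step, proposed new method).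
3. 5 ⇐ acetophenone 3 + 4‑methoxybenzaldehyde 4 (Claisen–Schmidt condensation).
4. 3 ⇐ phloroacetophenone 1 + prenyl bromide 2 (para‑selective O‑alkylation).
5. Ring order: rings A and B are bought; ring C (the pyranone) is the only ring formed, in step 3.

## Route

**Step 1**
Reactants: 1 2,4,6‑trihydroxyacetophenone; 2 prenyl bromide (1‑bromo‑3‑methylbut‑2‑ene)
Product: 3 1‑[2,6‑dihydroxy‑4‑(3‑methylbut‑2‑enyloxy)phenyl]ethanone
Conditions: 2 (1.05 equiv), K2CO3 (1.1 equiv), acetone, rt → 50 °C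
Reagents that add atoms: none
Why: Williamson O‑alkylation goes to the 4‑OH because it is the most acidic hydroxyl and the only one not hydrogen‑bonded to the acetyl C=O, and weak base in aprotic acetone disfavours C‑prenylation.

**Step 2**
Reactants: 3 1‑[2,6‑dihydroxy‑4‑(3‑methylbut‑2‑enyloxy)phenyl]ethanone; 4 4‑methoxybenzaldehyde
Product: 5 (E)‑1‑[2,6‑dihydroxy‑4‑(3‑methylbut‑2‑enyloxy)phenyl]‑3‑(4‑methoxyphenyl)prop‑2‑en‑1‑one
Conditions: 4 (1.2 equiv), KOH (50% aq., 10 equiv), EtOH, rt, 48 h; then cold 1 M HCl to pH 5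
Reagents that add atoms: none
Why: Claisen–Schmidt (crossed aldol) condensation with E1cB dehydration gives the conjugated E‑enone as the thermodynamic product, water is the only co‑product, and the allyl ether is inert to hydroxide.

**Step 3**
Reactants: 5 (E)‑1‑[2,6‑dihydroxy‑4‑(3‑methylbut‑2‑enyloxy)phenyl]‑3‑(4‑methoxyphenyl)prop‑2‑en‑1‑one
Product: 8 3,5‑dihydroxy‑2‑(4‑methoxyphenyl)‑7‑(3‑methylbut‑2‑enyloxy)chromen‑4‑one, via flavanone 6 (not isolated), via dihydroflavonol 7 (not isolated)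
Conditions: (±)‑trans‑2‑(phenylsulfonyl)‑3‑phenyloxaziridine (2.2 equiv, added slowly), KOt‑Bu (3 equiv), THF/t‑BuOH 4:1, 0 °C → rt; then 1 M HCl
Reagents that add atoms: (±)‑trans‑2‑(phenylsulfonyl)‑3‑phenyloxaziridine (Davis oxaziridine), O=S(=O)(c1ccccc1)N1OC1c1ccccc1
Why: Proposed new method: a peroxide‑free Algar–Flynn–Oyamada‑type oxidative cyclisation in which an N‑sulfonyloxaziridine replaces alkaline H2O2 – the 2'‑phenoxide of 5 closes 6‑endo onto the enone (oxa‑Michael, forming O1–C2), the flavanone enolate 6 is intercepted at C3 by electrophilic O‑transfer (Davis‑type hydroxylation) to give 7, and the enediolate of 7 takes up a second oxygen to a C3 gem‑diol that loses water and enolises to the aromatic 3‑hydroxy‑4‑pyranone 8; a purely electrophilic oxidant cannot epoxidise the enone (the Weitz–Scheffer channel that diverts 6'‑oxygenated chalcones to aurones under H2O2/NaOH) and at ≤ 20 °C it does not touch the prenyl alkene; closest known reaction types are the Algar–Flynn–Oyamada reaction and tandem conjugate addition/Davis enolate oxidation; C2 and C3 of 7 become sp2, so no stereocentre survives.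

**Step 4**
Reactants: 8 3,5‑dihydroxy‑2‑(4‑methoxyphenyl)‑7‑(3‑methylbut‑2‑enyloxy)chromen‑4‑one
Product: 9 3,5,7‑trihydroxy‑2‑(4‑methoxyphenyl)‑8‑(2‑methylbut‑3‑en‑2‑yl)chromen‑4‑one
Conditions: PhNEt2, 190 °C, sealed tube, Ar, 1–2 h
Reagents that add atoms: none
Why: Aromatic ortho‑Claisen ([3,3]‑sigmatropic) rearrangement bonds the tertiary allyl terminus to the ring and tautomerises back to the 7‑phenol; C8 is preferred over C6 because of the higher C7–C8 double‑bond character in 5‑hydroxychromones, the amine solvent suppresses acid‑mediated cyclisation onto the new alkene, and the step is a pure isomerisation with no stereocentre formed.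

## Compound list

1 | 1‑(2,4,6‑trihydroxyphenyl)ethanone (phloroacetophenone) | CC(=O)c1c(O)cc(O)cc1O | starting material
2 | 1‑bromo‑3‑methylbut‑2‑ene (prenyl bromide) | CC(C)=CCBr | starting material
3 | 1‑[2,6‑dihydroxy‑4‑(3‑methylbut‑2‑enyloxy)phenyl]ethanone | CC(=O)c1c(O)cc(OCC=C(C)C)cc1O | intermediate
4 | 4‑methoxybenzaldehyde | COc1ccc(C=O)cc1 | starting material
5 | (E)‑1‑[2,6‑dihydroxy‑4‑(3‑methylbut‑2‑enyloxy)phenyl]‑3‑(4‑methoxyphenyl)prop‑2‑en‑1‑one | COc1ccc(/C=C/C(=O)c2c(O)cc(OCC=C(C)C)cc2O)cc1 | intermediate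
6 | (±)‑5‑hydroxy‑2‑(4‑methoxyphenyl)‑7‑(3‑methylbut‑2‑enyloxy)chroman‑4‑one, formed as its potassium enolate; racemic, (2S) drawn | COc1ccc([C@@H]2CC(=O)c3c(O)cc(OCC=C(C)C)cc3O2)cc1 | intermediate (not isolated)
7 | (±)‑trans‑3,5‑dihydroxy‑2‑(4‑methoxyphenyl)‑7‑(3‑methylbut‑2‑enyloxy)chroman‑4‑one; racemic, (2R,3R) drawn | COc1ccc([C@@H]2[C@H](C(=O)c3c(O)cc(OCC=C(C)C)cc3O2)O)cc1 | intermediate (not isolated)
8 | 3,5‑dihydroxy‑2‑(4‑methoxyphenyl)‑7‑(3‑methylbut‑2‑enyloxy)chromen‑4‑one (7‑O‑prenylkaempferide) | COc1ccc(-c2oc3cc(OCC=C(C)C)cc(O)c3c(=O)c2O)cc1 | intermediate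
9 | 3,5,7‑trihydroxy‑2‑(4‑methoxyphenyl)‑8‑(2‑methylbut‑3‑en‑2‑yl)chromen‑4‑one (achiral) | C=CC(C)(C)c1c(O)cc(O)c2c(=O)c(O)c(-c3ccc(OC)cc3)oc12 | target

## Count and risk

Total steps: 4. Longest linear sequence: 4 (1 → 3 → 5 → 8 → 9).

**Step 3 (proposed new method) – most likely to fail.** The risks are slow trapping of the low‑concentration enolate, C‑hydroxylation of the electron‑rich phenoxide ring, over‑oxidation of the flavonolate at C2, and base‑induced ring contraction of 7 before the second O‑transfer. The fallback uses known chemistry only; it sets out from 5 and comes back at 8. MOMCl/i‑Pr2NEt (CH2Cl2, 0 °C) caps one of the two equivalent ortho‑hydroxyls to give (E)‑1‑[2‑hydroxy‑6‑(methoxymethoxy)‑4‑(3‑methylbut‑2‑enyloxy)phenyl]‑3‑(4‑methoxyphenyl)prop‑2‑en‑1‑one F1. Classical Algar–Flynn–Oyamada oxidation (30% H2O2, NaOH, MeOH, 0 °C → rt) then gives 3‑hydroxy‑5‑(methoxymethoxy)‑2‑(4‑methoxyphenyl)‑7‑(3‑methylbut‑2‑enyloxy)chromen‑4‑one F2, with the aurone by‑product removed by chromatography. 1 M HCl in MeOH/THF at rt cleaves the chelation‑labilised 5‑O‑MOM group without harming the prenyl ether and delivers 8.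

**Step 4 – regiochemistry and survival of the product.** The risks are competing migration to C6 and thermal cyclisation of the 7‑OH onto the new alkene. The fallback moves the rearrangement to the acetophenone stage, where both ortho positions are equivalent, and then builds the ring so that only the 8‑isomer can form; it sets out from 3 and comes back at 9. Heating 3 in PhNEt2 (190 °C) gives 1‑[2,4,6‑trihydroxy‑3‑(2‑methylbut‑3‑en‑2‑yl)phenyl]ethanone F3 as the single Claisen product. MOMCl (2.2 equiv)/i‑Pr2NEt protects the 4‑OH and the unhindered 6‑OH, leaving the chelated 2‑OH next to the tert‑alkyl group free, to give 1‑[2‑hydroxy‑4,6‑bis(methoxymethoxy)‑3‑(2‑methylbut‑3‑en‑2‑yl)phenyl]ethanone F4. KOH/EtOH condensation with 4 gives (E)‑1‑[2‑hydroxy‑4,6‑bis(methoxymethoxy)‑3‑(2‑methylbut‑3‑en‑2‑yl)phenyl]‑3‑(4‑methoxyphenyl)prop‑2‑en‑1‑one F5. Algar–Flynn–Oyamada oxidation (H2O2, NaOH, MeOH) closes the ring through the only free hydroxyl to give 3‑hydroxy‑5,7‑bis(methoxymethoxy)‑2‑(4‑methoxyphenyl)‑8‑(2‑methylbut‑3‑en‑2‑yl)chromen‑4‑one F6. HCl in MeOH at rt removes both MOM groups and gives 9.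

**Step 2 – condensation with two free ortho‑hydroxyls.** The risks are a sluggish reaction of the doubly deprotonated ketone with an electron‑rich aldehyde and partial cyclisation of the product. The fallback is a protecting‑group route; it sets out from 3 and comes back at 5. NaH/MOMCl (DMF, 0 °C) gives 1‑[2,6‑bis(methoxymethoxy)‑4‑(3‑methylbut‑2‑enyloxy)phenyl]ethanone F7. KOH/EtOH condensation with 4 then proceeds on a ketone with no acidic OH to give (E)‑1‑[2,6‑bis(methoxymethoxy)‑4‑(3‑methylbut‑2‑enyloxy)phenyl]‑3‑(4‑methoxyphenyl)prop‑2‑en‑1‑one F8. 1 M HCl in MeOH at rt removes both MOM groups to give 5; any flavanone 6 formed alongside is an equally good substrate for step 3.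

## Further compounds

F1 | step 3 | (E)‑1‑[2‑hydroxy‑6‑(methoxymethoxy)‑4‑(3‑methylbut‑2‑enyloxy)phenyl]‑3‑(4‑methoxyphenyl)prop‑2‑en‑1‑one | COCOc1cc(OCC=C(C)C)cc(O)c1C(=O)/C=C/c1ccc(OC)cc1
F2 | step 3 | 3‑hydroxy‑5‑(methoxymethoxy)‑2‑(4‑methoxyphenyl)‑7‑(3‑methylbut‑2‑enyloxy)chromen‑4‑one | COCOc1cc(OCC=C(C)C)cc2oc(-c3ccc(OC)cc3)c(O)c(=O)c12
F3 | step 4 | 1‑[2,4,6‑trihydroxy‑3‑(2‑methylbut‑3‑en‑2‑yl)phenyl]ethanone | CC(=O)c1c(O)cc(O)c(C(C)(C)C=C)c1O
F4 | step 4 | 1‑[2‑hydroxy‑4,6‑bis(methoxymethoxy)‑3‑(2‑methylbut‑3‑en‑2‑yl)phenyl]ethanone | CC(=O)c1c(OCOC)cc(OCOC)c(C(C)(C)C=C)c1O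
F5 | step 4 | (E)‑1‑[2‑hydroxy‑4,6‑bis(methoxymethoxy)‑3‑(2‑methylbut‑3‑en‑2‑yl)phenyl]‑3‑(4‑methoxyphenyl)prop‑2‑en‑1‑one | COCOc1cc(OCOC)c(C(=O)/C=C/c2ccc(OC)cc2)c(O)c1C(C)(C)C=C
F6 | step 4 | 3‑hydroxy‑5,7‑bis(methoxymethoxy)‑2‑(4‑methoxyphenyl)‑8‑(2‑methylbut‑3‑en‑2‑yl)chromen‑4‑one | C=CC(C)(C)c1c(OCOC)cc(OCOC)c2c(=O)c(O)c(-c3ccc(OC)cc3)oc12
F7 | step 2 | 1‑[2,6‑bis(methoxymethoxy)‑4‑(3‑methylbut‑2‑enyloxy)phenyl]ethanone | CC(=O)c1c(OCOC)cc(OCC=C(C)C)cc1OCOC
F8 | step 2 | (E)‑1‑[2,6‑bis(methoxymethoxy)‑4‑(3‑methylbut‑2‑enyloxy)phenyl]‑3‑(4‑methoxyphenyl)prop‑2‑en‑1‑one | COCOc1cc(OCC=C(C)C)cc(OCOC)c1C(=O)/C=C/c1ccc(OC)cc1
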